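**Plan**

- Retrosynthetic cuts: (i) the bond from the bridging CH2 to the ipso carbon of ring C (the 4-hydroxyphenyl ring); (ii) the CH2–CH2 bond of the ethano arm between ring A (the methoxy-phenol ring) and ring B (the 2-hydroxyphenyl ring); (iii) three O–benzyl bonds and the O–methyl bond.
- Feature used: the bridging carbon is a bare CH2 on ring A, at the carbon flanked by C–OMe and the arm-bearing carbon and para to C–OH, and it meets ring C at the carbon para to that ring's OH. It can therefore be carried as the formyl carbon of a ring-A benzaldehyde (the ester carbon of methyl orsellinate), and ring C as a para-oxygenated arylboronic acid. Because the two free CH positions of the resorcinol-type ring A are strongly nucleophilic, the bridging carbon is made to react as a nucleophilic diazo carbon and not as a benzylic cation.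
- Forward order: methyl orsellinate → 4-O-benzylation → 2-O-methylation (the ester hydrogen bond tells the two OH groups apart) → lateral lithiation of the ring methyl and benzylation (arm and ring B) → ester to aldehyde → one-pot tosylhydrazone formation and reductive coupling with the ring-C boronic acid → global hydrogenolysis.
- Stereochemistry: none to set; the target is achiral.

Key step: step 6

Remark: the target has no stereocentre and no stereogenic double bond, so no step has to set or preserve configuration. Compounds 1, 4, 9 and 10 are taken as commercially available.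

**Step 1**
Reactants: 1 methyl orsellinate (methyl 2,4-dihydroxy-6-methylbenzoate)
Product: 2 methyl 4-(benzyloxy)-2-hydroxy-6-methylbenzoate
Conditions: BnBr (1.05 equiv), K2CO3, acetone, reflux
Reagents that add atoms: benzyl bromide, BrCc1ccccc1
Why: Williamson etherification in which the 2-OH is tied up in a hydrogen bond to the ester carbonyl and is the weaker nucleophile, so one equivalent of benzyl bromide should alkylate the free 4-OH selectively.

**Step 2**
Reactants: 2 methyl 4-(benzyloxy)-2-hydroxy-6-methylbenzoate
Product: 3 methyl 4-(benzyloxy)-2-methoxy-6-methylbenzoate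
Conditions: MeI, K2CO3, DMF, 50 °C
Reagents that add atoms: iodomethane, CI
Why: Williamson methylation of the remaining chelated phenol, which should proceed in the dipolar aprotic solvent once deprotonation breaks the hydrogen bond.

**Step 3**
Reactants: 3 methyl 4-(benzyloxy)-2-methoxy-6-methylbenzoate; 4 2-(benzyloxy)benzyl bromide [1-(benzyloxy)-2-(bromomethyl)benzene]
Product: 6 methyl 4-(benzyloxy)-2-{2-[2-(benzyloxy)phenyl]ethyl}-6-methoxybenzoate, via benzylic lithium species 5 (not isolated)
Conditions: LDA (1.1 equiv), THF, −78 °C; then 4, −78 °C → rt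
Reagents that add atoms: none
Why: Lateral lithiation of an o-toluate, in which LDA removes a proton from the ring-A methyl group ortho to the ester (the anion is an extended ester dienolate), followed by SN2 benzylation that builds the CH2–CH2 arm and brings in ring B.

**Step 4**
Reactants: 6 methyl 4-(benzyloxy)-2-{2-[2-(benzyloxy)phenyl]ethyl}-6-methoxybenzoate
Product: 7 {4-(benzyloxy)-2-{2-[2-(benzyloxy)phenyl]ethyl}-6-methoxyphenyl}methanol
Conditions: LiAlH4, THF, 0 °C → reflux; H2O/aq NaOH work-up
Reagents that add atoms: none
Why: Hydride reduction of the di-ortho-substituted methyl ester to the primary benzylic alcohol, with a basic work-up so that the acid-sensitive, electron-rich benzylic alcohol does not ionise.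

**Step 5**
Reactants: 7 {4-(benzyloxy)-2-{2-[2-(benzyloxy)phenyl]ethyl}-6-methoxyphenyl}methanol
Product: 8 4-(benzyloxy)-2-{2-[2-(benzyloxy)phenyl]ethyl}-6-methoxybenzaldehyde
Conditions: activated MnO2, CH2Cl2, rt
Reagents that add atoms: none
Why: Heterogeneous MnO2 oxidation is selective for benzylic alcohols, stops at the aldehyde and is neutral, so the benzyl ethers and the electron-rich ring should be untouched.

**Step 6**
Reactants: 8 4-(benzyloxy)-2-{2-[2-(benzyloxy)phenyl]ethyl}-6-methoxybenzaldehyde; 9 p-toluenesulfonohydrazide; 10 4-(benzyloxy)phenylboronic acid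
Product: 14 5-(benzyloxy)-2-[4-(benzyloxy)benzyl]-1-{2-[2-(benzyloxy)phenyl]ethyl}-3-methoxybenzene, via N-tosylhydrazone 11 (not isolated), via aryldiazomethane 12 (not isolated), via diarylmethylboronic acid 13 (not isolated)
Conditions: 9 (1.05 equiv), 1,4-dioxane, 80 °C; then 10 (1.5 equiv), K2CO3 (2 equiv), 110 °C, N2, one pot
Reagents that add atoms: none
Why: Condensation of 8 with 9 gives the N-tosylhydrazone 11, which K2CO3 deprotonates so that Bamford–Stevens loss of sulfinate releases the aryldiazomethane 12; its nucleophilic diazo carbon adds to the empty p orbital of boronic acid 10, and a 1,2-shift of the aryl group from boron to carbon with loss of N2 forges the CH–C(ipso) bond to ring C, giving the benzylic boronic acid 13, which is protodeboronated in the basic medium to the CH2 of 14. The closest known reaction type is the metal-free reductive coupling of N-tosylhydrazones with arylboronic acids (Barluenga–Valdés coupling), established for aryl aldehyde hydrazones and electron-rich boronic acids. No ring is closed and no stereocentre remains, since 13 is a racemic transient whose C–B bond is replaced by C–H. The step needs site selectivity on both partners: ring C can only be attached through its boron-bearing carbon, para to its oxygen, and the bridging carbon reacts as a carbon nucleophile, so the nucleophilic CH positions of ring A (between the two oxygens, and between the oxygen and the arm), which would capture a benzylic cation, cannot interfere. Slow release of 12 from the hydrazone salt in the presence of excess 10 should keep carbene-derived pathways (azine formation, C–H insertion into the arm or the methoxy group) in the background.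

**Step 7**
Reactants: 14 5-(benzyloxy)-2-[4-(benzyloxy)benzyl]-1-{2-[2-(benzyloxy)phenyl]ethyl}-3-methoxybenzene
Product: 15 4-(4-hydroxybenzyl)-3-[2-(2-hydroxyphenyl)ethyl]-5-methoxyphenol (target)
Conditions: H2 (1 atm), 10% Pd/C, EtOAc–MeOH, rt
Reagents that add atoms: none
Why: Catalytic hydrogenolysis should cleave the three O-benzyl ethers in one operation, while the aryl methyl ether, the diarylmethane CH2 and the ethano arm are inert under these mild conditions.

**Compound list**

1 | methyl orsellinate (methyl 2,4-dihydroxy-6-methylbenzoate) | COC(=O)c1c(C)cc(O)cc1O | starting material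
2 | methyl 4-(benzyloxy)-2-hydroxy-6-methylbenzoate | COC(=O)c1c(C)cc(OCc2ccccc2)cc1O | intermediate
3 | methyl 4-(benzyloxy)-2-methoxy-6-methylbenzoate | COC(=O)c1c(C)cc(OCc2ccccc2)cc1OC | intermediate
4 | 2-(benzyloxy)benzyl bromide | BrCc1ccccc1OCc1ccccc1 | starting material
5 | benzylic lithium species of 3 (LiCH2 in place of the ring methyl; not isolated) | [Li]Cc1cc(OCc2ccccc2)cc(OC)c1C(=O)OC | intermediate
6 | methyl 4-(benzyloxy)-2-{2-[2-(benzyloxy)phenyl]ethyl}-6-methoxybenzoate | COC(=O)c1c(CCc2ccccc2OCc2ccccc2)cc(OCc2ccccc2)cc1OC | intermediate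
7 | {4-(benzyloxy)-2-{2-[2-(benzyloxy)phenyl]ethyl}-6-methoxyphenyl}methanol | OCc1c(CCc2ccccc2OCc2ccccc2)cc(OCc2ccccc2)cc1OC | intermediate
8 | 4-(benzyloxy)-2-{2-[2-(benzyloxy)phenyl]ethyl}-6-methoxybenzaldehyde | O=Cc1c(CCc2ccccc2OCc2ccccc2)cc(OCc2ccccc2)cc1OC | intermediate
9 | p-toluenesulfonohydrazide | Cc1ccc(cc1)S(=O)(=O)NN | starting material
10 | 4-(benzyloxy)phenylboronic acid | OB(O)c1ccc(OCc2ccccc2)cc1 | starting material
11 | (E)-N-tosylhydrazone of aldehyde 8 (not isolated) | Cc1ccc(cc1)S(=O)(=O)N/N=C/c1c(CCc2ccccc2OCc2ccccc2)cc(OCc2ccccc2)cc1OC | intermediate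
12 | aryldiazomethane derived from 11 (not isolated) | [N-]=[N+]=Cc1c(CCc2ccccc2OCc2ccccc2)cc(OCc2ccccc2)cc1OC | intermediate
13 | racemic [4-(benzyloxy)phenyl]{4-(benzyloxy)-2-{2-[2-(benzyloxy)phenyl]ethyl}-6-methoxyphenyl}methylboronic acid (not isolated) | OB(O)C(c1ccc(OCc2ccccc2)cc1)c1c(CCc2ccccc2OCc2ccccc2)cc(OCc2ccccc2)cc1OC | intermediate
14 | 5-(benzyloxy)-2-[4-(benzyloxy)benzyl]-1-{2-[2-(benzyloxy)phenyl]ethyl}-3-methoxybenzene | COc1cc(OCc2ccccc2)cc(CCc2ccccc2OCc2ccccc2)c1Cc1ccc(OCc2ccccc2)cc1 | intermediate
15 | 4-(4-hydroxybenzyl)-3-[2-(2-hydroxyphenyl)ethyl]-5-methoxyphenol | COc1cc(O)cc(CCc2ccccc2O)c1Cc1ccc(O)cc1 | target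

**Step count and risks**

Total step count: 7. Longest linear sequence: 7 steps (1 → 15).

Steps most likely to fail:

1. Step 6. Capture of the sterically shielded, di-ortho-substituted diazo carbon by boron may be slow, so that thermal nitrogen loss and carbene chemistry take over; protodeboronation of the benzylic boron intermediate may also be incomplete. Fallback: setting out from aldehyde 8, commercial 4-(benzyloxy)phenylmagnesium bromide (THF, 0 °C) should add to the formyl group to give the racemic diarylmethanol [4-(benzyloxy)phenyl]{4-(benzyloxy)-2-{2-[2-(benzyloxy)phenyl]ethyl}-6-methoxyphenyl}methanol F1. Ionic hydrogenation (Et3SiH, TFA, CH2Cl2, −40 → 0 °C) should then remove the doubly benzylic hydroxyl through the diarylmethyl cation, which excess silane traps, and the route is rejoined at 14.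

2. Step 3. Proton transfer from the newly formed, still acidic benzylic CH2 of the product to the lithiated ester may lead to double alkylation, and Claisen-type self-condensation of the lithiated ester with unreacted ester may compete. Fallback: setting out from 3, the lithiated ester is trapped with 2-(benzyloxy)benzaldehyde instead of the bromide; the alkoxide should lactonise irreversibly to the racemic dihydroisocoumarin 6-(benzyloxy)-3-[2-(benzyloxy)phenyl]-8-methoxy-3,4-dihydro-1H-isochromen-1-one F2. E1cB ring opening (KOt-Bu, THF) should give the stilbene acid 4-(benzyloxy)-2-{(E)-2-[2-(benzyloxy)phenyl]ethenyl}-6-methoxybenzoic acid F3. Diimide reduction (p-toluenesulfonohydrazide, NaOAc, aqueous DME, reflux), which spares benzyl ethers, should give 4-(benzyloxy)-2-{2-[2-(benzyloxy)phenyl]ethyl}-6-methoxybenzoic acid F4, and esterification (MeI, K2CO3, DMF) rejoins the route at 6.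

3. Step 1. Regiocontrol may be lost through competing alkylation of the hydrogen-bonded 2-hydroxyl, leading to over-benzylation. Fallback: setting out from 1, both hydroxyls are benzylated on purpose (BnBr 2.5 equiv, K2CO3, DMF, 60 °C) to give methyl 2,4-bis(benzyloxy)-6-methylbenzoate F5. Chelation-controlled cleavage of only the benzyl ether ortho to the ester (MgBr2·OEt2, toluene–Et2O, reflux) should then return to 2.

**Further compounds**

F1 | step 6 | [4-(benzyloxy)phenyl]{4-(benzyloxy)-2-{2-[2-(benzyloxy)phenyl]ethyl}-6-methoxyphenyl}methanol (racemic) | OC(c1ccc(OCc2ccccc2)cc1)c1c(CCc2ccccc2OCc2ccccc2)cc(OCc2ccccc2)cc1OC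
F2 | step 3 | 6-(benzyloxy)-3-[2-(benzyloxy)phenyl]-8-methoxy-3,4-dihydro-1H-isochromen-1-one (racemic) | O=C1OC(Cc2cc(OCc3ccccc3)cc(OC)c12)c1ccccc1OCc1ccccc1
F3 | step 3 | 4-(benzyloxy)-2-{(E)-2-[2-(benzyloxy)phenyl]ethenyl}-6-methoxybenzoic acid | OC(=O)c1c(/C=C/c2ccccc2OCc2ccccc2)cc(OCc2ccccc2)cc1OC
F4 | step 3 | 4-(benzyloxy)-2-{2-[2-(benzyloxy)phenyl]ethyl}-6-methoxybenzoic acid | OC(=O)c1c(CCc2ccccc2OCc2ccccc2)cc(OCc2ccccc2)cc1OC
F5 | step 1 | methyl 2,4-bis(benzyloxy)-6-methylbenzoate | COC(=O)c1c(C)cc(OCc2ccccc2)cc1OCc1ccccc1
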